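## The problem

Target 29 is a trimeric acylphloroglucinol. A central 2,4,6-trihydroxyphenyl ketone (ring B) carries at C3 and C5 two CH2 bridges to two fully substituted outer rings, ring A (acetyl) and ring C (2-methylpropanoyl), which are otherwise identical. Going round an outer ring there are C1 (bridge carbon), C2 OH, C3 methyl, C4 OMe, C5 acyl and C6 OH, so the three oxygens of one phloroglucinol must end differently and the only ether lies between the methyl and the acyl group. In the parent triphenol that oxygen is hydrogen-bonded to the ketone and flanked on both sides, and alkylating agents take the oxygen para to the acyl group first, so selective methylation cannot give the pattern. The only stereocentre is the (R)-configured α-carbon of the 2-methylbutanoyl group on ring B. It is remote, can neither control nor be controlled, and must be bought and then kept away from conditions that enolise an aryl ketone. The diarylmethane bridges form reversibly (quinone methide extrusion under strong acid, base or heat redistributes them), ring B is symmetrical and must be alkylated once at a time by two different partners, and the free polyphenols are air-sensitive, so the end game must be short and mild. A benzannulation becomes possible because the unit C6(OH)–C5(H)–C4(OMe)–C3(Me) maps atom for atom onto 3-methoxy-2-methylcyclobut-2-en-1-one 5 (C=O, CH2, C–OMe, C–Me), while C1–C2 with the bridge carbon and a protected oxygen is siloxyalkyne 8.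

## Retrosynthesis

**Second bridge.** In 29 the bond between ring B C5 and the CH2 group of ring C is cut, giving dimer 26 and benzylic alcohol 27, which reacts through ortho-quinone methide 28. The electrophile is placed on the outer ring because that ring has no free carbon and cannot condense with itself, and because the bridge carbon is then delivered by the ring synthesis and not by a separate one-carbon reagent. 26 has a single free ring carbon, so only one constitution can form. The forward reaction must be a mild, acid-catalysed alkylation that leaves the first bridge and the stereocentre alone.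

**First bridge.** The same cut in 26 gives ring B ketone 23 and benzylic alcohol 24 (through quinone methide 25). 23 has two equivalent free carbons, so it is used in excess to stop at single alkylation. Both fragments are simple monocyclic compounds.

**Ring B.** The aryl–acyl bond of 23 is cut to phloroglucinol 21 and (2R)-2-methylbutanoic acid 20 (through acid chloride 22). The stereocentre is introduced once, early, on the cheapest substrate. The forward Friedel–Crafts acylation must not racemise it.

**Outer rings, functional groups.** 24 and 27 are the desilylated forms of ketones 16 and 19 (two Si–O bonds each). The C5–acyl bond of 16 and 19 is traced back to an O6→C5 acyl shift in aryl esters 15 and 18, made from one phenol 13 with anhydrides 14 and 17. Direct C-acylation of 13 with a Lewis acid is rejected: the benzylic silyl ether on a trioxygenated ring would ionise. A photochemical acyl shift is neutral, and C5 is the only open position. One intermediate, 13, serves both outer rings.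

**Outer rings, skeleton (key step).** In 13 the bonds C1–C6 and C2–C3 are cut and the ring is opened to cyclobutenone 5 and siloxyalkyne 8. This cut is preferred to any stepwise functionalisation of a phloroglucinol because the three oxygens come from three different sources (ketene oxygen, alkyne oxygen, cyclobutenone ether) and are therefore differentiated without any selective step. The CH2OSi group marks C1 and C5 stays free. The forward reaction needs only heat and the correct orientation in one (2+2) addition.

**Four-carbon and two-carbon partners.** 5 comes from ethyl ether 4 by alkoxy exchange, and 4 from ketene 3 (cracked from diketene 1) and 1-ethoxyprop-1-yne 2. 8 comes from propargyl silyl ether 6 through ynolate 7.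

## Roads not taken

**Alternative 1:** Ring C is cut at C1–C2 and C5–C6. C1 and C6 would come from the α-carbon and ester carbon of methyl 3-[2,4,6-tris(benzyloxy)phenyl]propanoate A1, a protected ring B that already carries the bridge. C2 to C5 and the acyl group would come from 4-methoxy-3-methyl-6-(propan-2-yl)-2H-pyran-2-one A2. The lithium enolate of A1 adds to the lactone carbonyl of A2, the ring opens to a dienolate, and the carbon next to the freed ketone closes onto the ester (Claisen condensation) to give ketone A3.

- Merits: the bridge is part of the substrate, so this ring needs no diarylmethane coupling and no single alkylation of a symmetrical ring B. The acyl group and the ether arrive in place, so steps 5 to 8 of the chosen plan have no counterpart.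
- Weak points: the enolate can also attack C6 of A2 or deprotonate its vinylogous methyl group. After ring opening the most acidic hydrogen is the one at C1 between ester and ketone; once it is removed the ester is an enolate and no longer an electrophile, so the closure must be forced on a polyanion. The step is needed twice on one ring B, and the (R)-acyl group must then be placed on the last carbon of a protected trimer, at the most valuable stage.
- Comparison: step counts are close and the bridge construction is better here. The chosen plan sets against it a neutral pericyclic cascade with built-in regiocontrol, one intermediate 13 for both outer rings, and the early introduction of the stereocentre in step 9.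

**Alternative 2:** Ring A is cut at C3–C4 and C5–C6. 1-Methoxy-1,3-bis(trimethylsilyloxy)penta-1,3-diene A4 would supply C6, C1, C2, C3 and the methyl group; 4-methoxybut-3-yn-2-one A5 would supply C4, C5 and the acetyl group. (4+2) Cycloaddition, loss of the methoxy group of the acetal carbon as its silyl ether and desilylation should give 1-(4,6-dihydroxy-2-methoxy-3-methylphenyl)ethan-1-one A6.

- Merits: this is the shortest way to an outer ring. The acyl group and the correctly placed ether are present after one ring-forming step, C1 is the only free carbon, and no protecting groups are carried. Here it is better than the chosen plan, which spends two further steps per ring on the acyl group.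
- Weak points: A5 is a push–pull alkyne whose electrophilic carbon carries a donor, so it is a sluggish dienophile and a fragile compound, and a second such ynone is needed for ring C. The regiochemistry rests on this weakened polarisation. A6 has no bridge carbon; when a one-carbon electrophile is added, the benzylic electrophile that forms meets unreacted A6 and tends to give the symmetrical two-ring compound.
- Comparison: the chosen plan sets against the shorter monomer synthesis two strongly polarised partners in step 4 and a bridge carbon delivered on a ring without a free carbon, so that 25 and 28 can only be captured by ring B.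

**Alternative 3:** Ring B is built last, forming B5–B6, B3–B4 and B1–B2. The ketene made with an amine base from 3-[2,6-bis(benzyloxy)-4-methoxy-3-methyl-5-(2-methylpropanoyl)phenyl]propanoyl chloride A7 adds to tert-butoxyethyne A8 to give cyclobutenone A9. Heating A9 with siloxyalkyne A10 (the ring A arm) runs the same cascade as step 4 and gives phenol A11 with both arms in place.

- Merits: both bridges come in with the fragments, so there is no diarylmethane coupling, no statistical alkylation of ring B and no bridge redistribution, and the union is highly convergent. In this respect it is superior.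
- Weak points: A7 and A10 presuppose fully differentiated outer rings, so the main problem is only moved. A monoalkylketene dimerises readily. The tert-butyl ethers of A8 and A9 lose 2-methylpropene in the temperature range of the benzannulation. A11 has B1 and ring A C5 both unacylated, so two different acyl groups, one of them from 22 with the stereocentre, must be placed late on two similar carbons. Three kinds of oxygen protection must be removed at the end.
- Comparison: the chosen plan is shorter and keeps the benzannulation for the problem it solves best, the oxygen pattern of the outer rings.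

Key step: step 4

Assumption: (2R)-2-methylbutanoic acid 20 is taken to be purchasable as the single enantiomer; the quaternary carbon of intermediate 10 is racemic and disappears within step 4.

## Steps

Step 1
Reactants: 1 diketene (4-methylideneoxetan-2-one); 2 1-ethoxyprop-1-yne
Product: 4 3-ethoxy-2-methylcyclobut-2-en-1-one, via ketene 3 (not isolated)
Conditions: 1, 550 °C (hot tube, N2 stream); gas passed into 2, CH2Cl2, −20 °C → rt; surplus ketene vented with the N2 stream
Reagents that add atoms: none
Why: Thermal cracking of diketene is a retro-(2+2) reaction that gives two molecules of ketene; one of them undergoes the known (2+2) cycloaddition with the 1-alkoxyalkyne and the other leaves with the gas stream. The nucleophilic methyl-bearing alkyne carbon bonds to the ketene carbonyl carbon, so ethoxy ends at C3 and methyl at C2.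

Step 2
Reactants: 4 3-ethoxy-2-methylcyclobut-2-en-1-one
Product: 5 3-methoxy-2-methylcyclobut-2-en-1-one
Conditions: MeOH (solvent), camphor-10-sulfonic acid (5 mol%), 3 Å molecular sieves, rt; evaporate and repeat once
Reagents that add atoms: methanol, CO
Why: Acid-catalysed alkoxy exchange of a vinylogous ester by addition of methanol at C3 and loss of ethanol, the same addition–elimination by which aqueous acid hydrolyses 3-alkoxycyclobutenones. Methanol as solvent drives the equilibrium, and at room temperature the ring does not open to the vinylketene.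

Step 3
Reactants: 6 tert-butyldimethyl(prop-2-yn-1-yloxy)silane
Product: 8 [3-(tert-butyldimethylsilyloxy)prop-1-yn-1-yl]oxy-tri(propan-2-yl)silane, via lithium ynolate 7 (not isolated)
Conditions: LiN(SiMe3)2, THF, −78 °C; t-BuOOLi (from t-BuOOH and LiN(SiMe3)2), −78 → 0 °C; i-Pr3SiOTf, −78 → 0 °C
Reagents that add atoms: tert-butyl hydroperoxide, CC(C)(C)OO; tri(propan-2-yl)silyl trifluoromethanesulfonate, CC(C)[Si](OS(=O)(=O)C(F)(F)F)(C(C)C)C(C)C
Why: The lithium acetylide is oxidised by lithium tert-butyl peroxide to the ynolate (the known one-flask route from terminal alkynes to siloxyalkynes), which the bulky silyl triflate traps on oxygen. The tri(propan-2-yl)silyl group makes the ynol ether stable to chromatography and to heat.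

Step 4
Reactants: 5 3-methoxy-2-methylcyclobut-2-en-1-one; 8 [3-(tert-butyldimethylsilyloxy)prop-1-yn-1-yl]oxy-tri(propan-2-yl)silane
Product: 13 2-[(tert-butyldimethylsilyloxy)methyl]-5-methoxy-4-methyl-3-[tri(propan-2-yl)silyloxy]phenol, via vinylketene 9 (not isolated), via vinylcyclobutenone 10 (not isolated), via dienylketene 11 (not isolated), via cyclohexadienone 12 (not isolated)
Conditions: toluene, 80 °C then 110 °C (8 in 1.3-fold excess)
Reagents that add atoms: none
Why: On heating, 5 opens by conrotatory 4π electrocyclic cleavage of its C1–C4 bond to vinylketene 9. Alkyne 8 adds across the ketene C=C bond in a (2+2) cycloaddition: its nucleophilic carbon, the one bearing CH2OSi, bonds to the ketene carbonyl carbon (ring bond C1–C6) and its oxygen-bearing carbon bonds to the methyl-bearing ketene carbon (bond C2–C3), giving 10. A second 4π opening turns 10 into dienylketene 11, whose thermal disrotatory 6π electrocyclisation joins the ketene carbon to the terminal CH2 and closes the six-membered ring as 12; enolisation gives phenol 13. The closest known reaction type is the Danheiser benzannulation of cyclobutenones with trialkylsilyloxyalkynes, and the long-known formation of 3,5-dialkoxyphenols from 3-alkoxycyclobutenones and alkoxyalkynes shows that an alkoxy group on the four-membered ring is tolerated. No stereocentre remains: the quaternary carbon of 10 is racemic and becomes trigonal on opening, and since 10 opens reversibly, material drains through the one geometry of 11 that can cyclise. The step needs regioselectivity in the (2+2) addition, which the strong polarisation of both partners secures (donor oxygen on the alkyne, acceptor carbonyl carbon on the ketene). It also needs the alkyne to survive: the bulky silyl group suppresses the 1,3-silyl shift to a silylketene, and the slight excess of 8 keeps 9 from acylating the new phenol.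

Step 5
Reactants: 13 2-[(tert-butyldimethylsilyloxy)methyl]-5-methoxy-4-methyl-3-[tri(propan-2-yl)silyloxy]phenol; 14 acetic anhydride
Product: 15 [2-[(tert-butyldimethylsilyloxy)methyl]-5-methoxy-4-methyl-3-[tri(propan-2-yl)silyloxy]phenyl] acetate
Conditions: pyridine, 4-(dimethylamino)pyridine (10 mol%), CH2Cl2, 0 °C → rt
Reagents that add atoms: none
Why: O-Acylation of the only free hydroxyl with nucleophilic catalysis by 4-(dimethylamino)pyridine; the silyl ethers are inert under these basic conditions.

Step 6
Reactants: 15 [2-[(tert-butyldimethylsilyloxy)methyl]-5-methoxy-4-methyl-3-[tri(propan-2-yl)silyloxy]phenyl] acetate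
Product: 16 1-[2-hydroxy-3-[(tert-butyldimethylsilyloxy)methyl]-6-methoxy-5-methyl-4-[tri(propan-2-yl)silyloxy]phenyl]ethan-1-one
Conditions: hν (254 nm, quartz), degassed cyclohexane (0.01 M), rt
Reagents that add atoms: none
Why: Photo-Fries rearrangement: excitation cleaves the aryl O–acyl bond to a caged aryloxy/acetyl radical pair, which can recombine productively only at C5, the one unsubstituted ortho or para carbon, and then tautomerises to the hydrogen-bonded 2-hydroxyaryl ketone. The conditions are neutral, so the ionisable benzylic C–O bond and both silyl ethers, which a Lewis-acid Friedel–Crafts or Fries reaction would destroy, should survive.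

Step 7
Reactants: 13 2-[(tert-butyldimethylsilyloxy)methyl]-5-methoxy-4-methyl-3-[tri(propan-2-yl)silyloxy]phenol; 17 2-methylpropanoic anhydride
Product: 18 [2-[(tert-butyldimethylsilyloxy)methyl]-5-methoxy-4-methyl-3-[tri(propan-2-yl)silyloxy]phenyl] 2-methylpropanoate
Conditions: pyridine, 4-(dimethylamino)pyridine (10 mol%), CH2Cl2, 0 °C → rt
Reagents that add atoms: none
Why: Same O-acylation as step 5 with the branched anhydride.

Step 8
Reactants: 18 [2-[(tert-butyldimethylsilyloxy)methyl]-5-methoxy-4-methyl-3-[tri(propan-2-yl)silyloxy]phenyl] 2-methylpropanoate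
Product: 19 1-[2-hydroxy-3-[(tert-butyldimethylsilyloxy)methyl]-6-methoxy-5-methyl-4-[tri(propan-2-yl)silyloxy]phenyl]-2-methylpropan-1-one
Conditions: hν (254 nm, quartz), degassed cyclohexane (0.01 M), rt
Reagents that add atoms: none
Why: Photo-Fries rearrangement as in step 6; recombination inside the solvent cage is expected to outrun loss of CO from the 2-methylpropanoyl radical at room temperature.

Step 9
Reactants: 20 (2R)-2-methylbutanoic acid; 21 phloroglucinol (benzene-1,3,5-triol)
Product: 23 (2R)-2-methyl-1-(2,4,6-trihydroxyphenyl)butan-1-one, via acid chloride 22 (not isolated)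
Conditions: (COCl)2, N,N-dimethylformamide (cat.), CH2Cl2, 0 °C → rt; then 21, AlCl3 (4 equiv), CH2Cl2–MeNO2, 0 °C → rt; aq. HCl
Reagents that add atoms: none
Why: The acid chloride is made without base (no ketene, hence no racemisation) and used at once in a Friedel–Crafts acylation of phloroglucinol; the first acyl group deactivates the ring, so monoacylation is expected. The stereocentre is not a reacting centre; low temperature limits AlCl3-promoted enolisation, and the optical purity of 23 is to be checked at this stage.

Step 10
Reactants: 16 1-[2-hydroxy-3-[(tert-butyldimethylsilyloxy)methyl]-6-methoxy-5-methyl-4-[tri(propan-2-yl)silyloxy]phenyl]ethan-1-one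
Product: 24 1-[2,4-dihydroxy-3-(hydroxymethyl)-6-methoxy-5-methylphenyl]ethan-1-one
Conditions: Bu4NF (2.5 equiv), AcOH (2.5 equiv), THF, 0 °C → rt
Reagents that add atoms: none
Why: Fluoride cleaves the aryl and the primary alkyl silyl ether; acetic acid protonates the phenoxide as it forms, so the 2-hydroxybenzyl alcohol does not eliminate to the quinone methide before a nucleophile is present. 24 has no free ring carbon and cannot alkylate itself; it is used without storage.

Step 11
Reactants: 24 1-[2,4-dihydroxy-3-(hydroxymethyl)-6-methoxy-5-methylphenyl]ethan-1-one; 23 (2R)-2-methyl-1-(2,4,6-trihydroxyphenyl)butan-1-one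
Product: 26 (2R)-1-[3-[(3-acetyl-2,6-dihydroxy-4-methoxy-5-methylphenyl)methyl]-2,4,6-trihydroxyphenyl]-2-methylbutan-1-one, via quinone methide 25 (not isolated)
Conditions: p-toluenesulfonic acid monohydrate (10 mol%), MeCN, 0 °C → rt (23 in 3-fold excess, recovered)
Reagents that add atoms: none
Why: Acid-catalysed dehydration of the 2-hydroxybenzyl alcohol gives ortho-quinone methide 25 (as its protonated form), which ring B attacks with one of its two equivalent free carbons, a Friedel–Crafts alkylation of a phloroglucinol by an ortho-quinone methide. The excess of 23 holds the reaction at single alkylation, and catalytic acid at room temperature should neither enolise the α-branched ketone nor reopen the bridge.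

Step 12
Reactants: 19 1-[2-hydroxy-3-[(tert-butyldimethylsilyloxy)methyl]-6-methoxy-5-methyl-4-[tri(propan-2-yl)silyloxy]phenyl]-2-methylpropan-1-one
Product: 27 1-[2,4-dihydroxy-3-(hydroxymethyl)-6-methoxy-5-methylphenyl]-2-methylpropan-1-one
Conditions: Bu4NF (2.5 equiv), AcOH (2.5 equiv), THF, 0 °C → rt
Reagents that add atoms: none
Why: Buffered fluoride desilylation as in step 10.

Step 13
Reactants: 26 (2R)-1-[3-[(3-acetyl-2,6-dihydroxy-4-methoxy-5-methylphenyl)methyl]-2,4,6-trihydroxyphenyl]-2-methylbutan-1-one; 27 1-[2,4-dihydroxy-3-(hydroxymethyl)-6-methoxy-5-methylphenyl]-2-methylpropan-1-one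
Product: 29 (2R)-1-[3-[(3-acetyl-2,6-dihydroxy-4-methoxy-5-methylphenyl)methyl]-5-[[2,6-dihydroxy-4-methoxy-3-methyl-5-(2-methylpropanoyl)phenyl]methyl]-2,4,6-trihydroxyphenyl]-2-methylbutan-1-one, via quinone methide 28 (not isolated)
Conditions: p-toluenesulfonic acid monohydrate (10 mol%), MeCN, 0 °C → rt (27 in 1.2-fold excess)
Reagents that add atoms: none
Why: Same reaction type as step 11; 26 has a single free ring carbon, on ring B, so only one constitution can form, and ring C has none, so 28 cannot add to its own precursor. Mild catalytic acid and a short reaction time are chosen to avoid redistribution of the first bridge and to leave the (R)-centre untouched.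

## Compound list

1 | diketene (4-methylideneoxetan-2-one) | C=C1CC(=O)O1 | starting material
2 | 1-ethoxyprop-1-yne | CCOC#CC | starting material
3 | ketene | C=C=O | intermediate
4 | 3-ethoxy-2-methylcyclobut-2-en-1-one | CCOC1=C(C)C(=O)C1 | intermediate
5 | 3-methoxy-2-methylcyclobut-2-en-1-one | COC1=C(C)C(=O)C1 | intermediate
6 | tert-butyldimethyl(prop-2-yn-1-yloxy)silane | C#CCO[Si](C)(C)C(C)(C)C | starting material
7 | lithium 3-(tert-butyldimethylsilyloxy)prop-1-yn-1-olate | [Li+].[O-]C#CCO[Si](C)(C)C(C)(C)C | intermediate
8 | [3-(tert-butyldimethylsilyloxy)prop-1-yn-1-yl]oxy-tri(propan-2-yl)silane | CC(C)[Si](OC#CCO[Si](C)(C)C(C)(C)C)(C(C)C)C(C)C | intermediate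
9 | 3-methoxy-2-methylbuta-1,3-dien-1-one (vinylketene) | C=C(OC)C(C)=C=O | intermediate
10 | 2-[(tert-butyldimethylsilyloxy)methyl]-4-(1-methoxyethenyl)-4-methyl-3-[tri(propan-2-yl)silyloxy]cyclobut-2-en-1-one (racemic) | O=C1C(CO[Si](C)(C)C(C)(C)C)=C(O[Si](C(C)C)(C(C)C)C(C)C)C1(C)C(=C)OC | intermediate
11 | 2-[(tert-butyldimethylsilyloxy)methyl]-5-methoxy-4-methyl-3-[tri(propan-2-yl)silyloxy]hexa-1,3,5-trien-1-one (ketene carbon and methoxyvinyl group cis on the central double bond) | O=C=C(CO[Si](C)(C)C(C)(C)C)/C(O[Si](C(C)C)(C(C)C)C(C)C)=C(C)\C(=C)OC | intermediate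
12 | 2-[(tert-butyldimethylsilyloxy)methyl]-5-methoxy-4-methyl-3-[tri(propan-2-yl)silyloxy]cyclohexa-2,4-dien-1-one | O=C1CC(OC)=C(C)C(O[Si](C(C)C)(C(C)C)C(C)C)=C1CO[Si](C)(C)C(C)(C)C | intermediate
13 | 2-[(tert-butyldimethylsilyloxy)methyl]-5-methoxy-4-methyl-3-[tri(propan-2-yl)silyloxy]phenol | Oc1cc(OC)c(C)c(O[Si](C(C)C)(C(C)C)C(C)C)c1CO[Si](C)(C)C(C)(C)C | intermediate
14 | acetic anhydride | CC(=O)OC(C)=O | starting material
15 | [2-[(tert-butyldimethylsilyloxy)methyl]-5-methoxy-4-methyl-3-[tri(propan-2-yl)silyloxy]phenyl] acetate | CC(=O)Oc1cc(OC)c(C)c(O[Si](C(C)C)(C(C)C)C(C)C)c1CO[Si](C)(C)C(C)(C)C | intermediate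
16 | 1-[2-hydroxy-3-[(tert-butyldimethylsilyloxy)methyl]-6-methoxy-5-methyl-4-[tri(propan-2-yl)silyloxy]phenyl]ethan-1-one | CC(=O)c1c(O)c(CO[Si](C)(C)C(C)(C)C)c(O[Si](C(C)C)(C(C)C)C(C)C)c(C)c1OC | intermediate
17 | 2-methylpropanoic anhydride | CC(C)C(=O)OC(=O)C(C)C | starting material
18 | [2-[(tert-butyldimethylsilyloxy)methyl]-5-methoxy-4-methyl-3-[tri(propan-2-yl)silyloxy]phenyl] 2-methylpropanoate | CC(C)C(=O)Oc1cc(OC)c(C)c(O[Si](C(C)C)(C(C)C)C(C)C)c1CO[Si](C)(C)C(C)(C)C | intermediate
19 | 1-[2-hydroxy-3-[(tert-butyldimethylsilyloxy)methyl]-6-methoxy-5-methyl-4-[tri(propan-2-yl)silyloxy]phenyl]-2-methylpropan-1-one | CC(C)C(=O)c1c(O)c(CO[Si](C)(C)C(C)(C)C)c(O[Si](C(C)C)(C(C)C)C(C)C)c(C)c1OC | intermediate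
20 | (2R)-2-methylbutanoic acid | CC[C@@H](C)C(=O)O | starting material
21 | phloroglucinol (benzene-1,3,5-triol) | Oc1cc(O)cc(O)c1 | starting material
22 | (2R)-2-methylbutanoyl chloride | CC[C@@H](C)C(Cl)=O | intermediate
23 | (2R)-2-methyl-1-(2,4,6-trihydroxyphenyl)butan-1-one | CC[C@@H](C)C(=O)c1c(O)cc(O)cc1O | intermediate
24 | 1-[2,4-dihydroxy-3-(hydroxymethyl)-6-methoxy-5-methylphenyl]ethan-1-one | CC(=O)c1c(O)c(CO)c(O)c(C)c1OC | intermediate
25 | 4-acetyl-5-hydroxy-3-methoxy-2-methyl-6-methylidenecyclohexa-2,4-dien-1-one | O=C1C(C)=C(OC)C(C(C)=O)=C(O)C1=C | intermediate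
26 | (2R)-1-[3-[(3-acetyl-2,6-dihydroxy-4-methoxy-5-methylphenyl)methyl]-2,4,6-trihydroxyphenyl]-2-methylbutan-1-one | CC[C@@H](C)C(=O)c1c(O)cc(O)c(Cc2c(O)c(C)c(OC)c(C(C)=O)c2O)c1O | intermediate
27 | 1-[2,4-dihydroxy-3-(hydroxymethyl)-6-methoxy-5-methylphenyl]-2-methylpropan-1-one | CC(C)C(=O)c1c(O)c(CO)c(O)c(C)c1OC | intermediate
28 | 5-hydroxy-3-methoxy-2-methyl-6-methylidene-4-(2-methylpropanoyl)cyclohexa-2,4-dien-1-one | O=C1C(C)=C(OC)C(C(=O)C(C)C)=C(O)C1=C | intermediate
29 | (2R)-1-[3-[(3-acetyl-2,6-dihydroxy-4-methoxy-5-methylphenyl)methyl]-5-[[2,6-dihydroxy-4-methoxy-3-methyl-5-(2-methylpropanoyl)phenyl]methyl]-2,4,6-trihydroxyphenyl]-2-methylbutan-1-one | CC[C@@H](C)C(=O)c1c(O)c(Cc2c(O)c(C)c(OC)c(C(C)=O)c2O)c(O)c(Cc2c(O)c(C)c(OC)c(C(=O)C(C)C)c2O)c1O | target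

## Step count and least certain steps

Total: 13 steps. Longest linear sequence: 8 steps (1, 2, 4, 5, 6, 10, 11, 13).

**Step 4 (key step).** The donor-substituted cyclobutenone 5 may open only at a temperature at which 8 is lost by silyl migration to a silylketene, 9 condenses with itself, 9 acylates the phenol as it forms, or the new 2-hydroxybenzyl silyl ether loses silanol. The fallback makes vinylketene 9 at room temperature by 1,4-dehydrochlorination instead of ring opening. It sets out from 8 and a purchased keto ester, and comes back to the route at 9. Methyl 2-methyl-3-oxobutanoate F1 is converted with trimethyl orthoformate and catalytic H2SO4 in methanol into methyl 3-methoxy-2-methylbut-2-enoate F2. Saponification with LiOH in aqueous THF gives 3-methoxy-2-methylbut-2-enoic acid F3, and oxalyl chloride gives 3-methoxy-2-methylbut-2-enoyl chloride F4. Triethylamine added to F4 and 8 in toluene at 0 °C → rt should remove a γ-hydrogen and chloride to give 9, which 8 traps as 10. Warming to 80 °C then carries 10 through 11 and 12 to 13.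

**Step 2.** The exchange may stop short, so that ethyl ether is carried into step 4, or the strained vinylogous ester may be cleaved by solvolysis. The fallback sets out from 4 and returns at 5. Dilute aqueous HCl at room temperature hydrolyses 4 to 3-hydroxy-2-methylcyclobut-2-en-1-one F5, the enol of 2-methylcyclobutane-1,3-dione. Its two carbonyl positions are equivalent, so O-methylation of the acidic enol with Me3SiCHN2 in methanol–toluene at 0 °C can give only 5.

**Steps 6 and 8.** The radical pair may escape the solvent cage and return phenol 13; the strongly absorbing product may stop conversion; with 18, the acyl radical may lose CO. The fallback replaces the photochemical shift by an anionic one. It sets out from 13 and returns at 16 and 19. N-Bromosuccinimide in MeCN at −20 °C brominates the only free carbon to give 2-bromo-6-[(tert-butyldimethylsilyloxy)methyl]-3-methoxy-4-methyl-5-[tri(propan-2-yl)silyloxy]phenol F6. Acylation with 14 or 17 as in steps 5 and 7 gives [2-bromo-6-[(tert-butyldimethylsilyloxy)methyl]-3-methoxy-4-methyl-5-[tri(propan-2-yl)silyloxy]phenyl] acetate F7 or [2-bromo-6-[(tert-butyldimethylsilyloxy)methyl]-3-methoxy-4-methyl-5-[tri(propan-2-yl)silyloxy]phenyl] 2-methylpropanoate F8. t-BuLi (2.1 equiv) in THF at −95 °C effects bromine–lithium exchange, and the aryllithium attacks the neighbouring ester carbonyl (anionic Fries-type 1,3 O→C acyl shift). Protonation gives 16 or 19.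

**Step 9.** Enolisation of AlCl3-bound acyl species may erode the configuration at the α-carbon. The fallback avoids Lewis acid. It sets out from 20 and 21 and returns at 23. 21 is protected with chloromethyl methyl ether and i-Pr2NEt to give 1,3,5-tris(methoxymethoxy)benzene F9. 20 is converted with 1,1'-carbonyldiimidazole and N,O-dimethylhydroxylamine hydrochloride into (2R)-N-methoxy-N,2-dimethylbutanamide F10. Lithiation of F9 with n-BuLi (THF, 0 °C) between two directing oxygens and addition of F10 at −78 °C give (2R)-2-methyl-1-[2,4,6-tris(methoxymethoxy)phenyl]butan-1-one F11. HCl in methanol at room temperature removes the acetals to give 23.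

**Step 13 (step 11 shares the chemistry).** Acid may reopen the first bridge by quinone methide extrusion and redistribute the rings to symmetrical trimers, and slow capture at the crowded last carbon of 26 may leave 28 to react with itself. The fallback generates 28 without acid, by fluoride-triggered elimination in the presence of the phenoxide of 26. It sets out from 19 and returns at 28. HF·pyridine buffered with pyridine in THF at 0 °C removes only the primary silyl ether to give 1-[2-hydroxy-3-(hydroxymethyl)-6-methoxy-5-methyl-4-[tri(propan-2-yl)silyloxy]phenyl]-2-methylpropan-1-one F12. Acetic anhydride (1.1 equiv) in pyridine acetylates the primary alcohol to give [2-hydroxy-4-methoxy-5-methyl-3-(2-methylpropanoyl)-6-[tri(propan-2-yl)silyloxy]phenyl]methyl acetate F13. Bu4NF added to F13 and 26 in THF at −20 °C cleaves the aryl silyl ether; the phenoxide expels acetate to give 28, which the phenoxide of 26 captures at carbon to give 29.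

## Further compounds

F1 | step 4 | methyl 2-methyl-3-oxobutanoate | COC(=O)C(C)C(C)=O
F2 | step 4 | methyl 3-methoxy-2-methylbut-2-enoate (E/Z mixture) | COC(=O)C(C)=C(C)OC
F3 | step 4 | 3-methoxy-2-methylbut-2-enoic acid | OC(=O)C(C)=C(C)OC
F4 | step 4 | 3-methoxy-2-methylbut-2-enoyl chloride | ClC(=O)C(C)=C(C)OC
F5 | step 2 | 3-hydroxy-2-methylcyclobut-2-en-1-one (enol of 2-methylcyclobutane-1,3-dione) | CC1=C(O)CC1=O
F6 | step 6 | 2-bromo-6-[(tert-butyldimethylsilyloxy)methyl]-3-methoxy-4-methyl-5-[tri(propan-2-yl)silyloxy]phenol | Oc1c(Br)c(OC)c(C)c(O[Si](C(C)C)(C(C)C)C(C)C)c1CO[Si](C)(C)C(C)(C)C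
F7 | step 6 | [2-bromo-6-[(tert-butyldimethylsilyloxy)methyl]-3-methoxy-4-methyl-5-[tri(propan-2-yl)silyloxy]phenyl] acetate | CC(=O)Oc1c(Br)c(OC)c(C)c(O[Si](C(C)C)(C(C)C)C(C)C)c1CO[Si](C)(C)C(C)(C)C
F8 | step 8 | [2-bromo-6-[(tert-butyldimethylsilyloxy)methyl]-3-methoxy-4-methyl-5-[tri(propan-2-yl)silyloxy]phenyl] 2-methylpropanoate | CC(C)C(=O)Oc1c(Br)c(OC)c(C)c(O[Si](C(C)C)(C(C)C)C(C)C)c1CO[Si](C)(C)C(C)(C)C
F9 | step 9 | 1,3,5-tris(methoxymethoxy)benzene | COCOc1cc(OCOC)cc(OCOC)c1
F10 | step 9 | (2R)-N-methoxy-N,2-dimethylbutanamide | CC[C@@H](C)C(=O)N(C)OC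
F11 | step 9 | (2R)-2-methyl-1-[2,4,6-tris(methoxymethoxy)phenyl]butan-1-one | CC[C@@H](C)C(=O)c1c(OCOC)cc(OCOC)cc1OCOC
F12 | step 13 | 1-[2-hydroxy-3-(hydroxymethyl)-6-methoxy-5-methyl-4-[tri(propan-2-yl)silyloxy]phenyl]-2-methylpropan-1-one | CC(C)C(=O)c1c(O)c(CO)c(O[Si](C(C)C)(C(C)C)C(C)C)c(C)c1OC
F13 | step 13 | [2-hydroxy-4-methoxy-5-methyl-3-(2-methylpropanoyl)-6-[tri(propan-2-yl)silyloxy]phenyl]methyl acetate | CC(C)C(=O)c1c(O)c(COC(C)=O)c(O[Si](C(C)C)(C(C)C)C(C)C)c(C)c1OC
A1 | alternative 1 | methyl 3-[2,4,6-tris(benzyloxy)phenyl]propanoate | COC(=O)CCc1c(OCc2ccccc2)cc(OCc2ccccc2)cc1OCc1ccccc1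
A2 | alternative 1 | 4-methoxy-3-methyl-6-(propan-2-yl)-2H-pyran-2-one | COC1=C(C)C(=O)OC(C(C)C)=C1
A3 | alternative 1 | 1-[2,4-dihydroxy-6-methoxy-5-methyl-3-[[2,4,6-tris(benzyloxy)phenyl]methyl]phenyl]-2-methylpropan-1-one | CC(C)C(=O)c1c(OC)c(C)c(O)c(Cc2c(OCc3ccccc3)cc(OCc3ccccc3)cc2OCc2ccccc2)c1O
A4 | alternative 2 | 1-methoxy-1,3-bis(trimethylsilyloxy)penta-1,3-diene | COC(O[Si](C)(C)C)=CC(O[Si](C)(C)C)=CC
A5 | alternative 2 | 4-methoxybut-3-yn-2-one | COC#CC(C)=O
A6 | alternative 2 | 1-(4,6-dihydroxy-2-methoxy-3-methylphenyl)ethan-1-one | CC(=O)c1c(OC)c(C)c(O)cc1O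
A7 | alternative 3 | 3-[2,6-bis(benzyloxy)-4-methoxy-3-methyl-5-(2-methylpropanoyl)phenyl]propanoyl chloride | ClC(=O)CCc1c(OCc2ccccc2)c(C)c(OC)c(C(=O)C(C)C)c1OCc1ccccc1
A8 | alternative 3 | tert-butoxyethyne | CC(C)(C)OC#C
A9 | alternative 3 | 4-[[2,6-bis(benzyloxy)-4-methoxy-3-methyl-5-(2-methylpropanoyl)phenyl]methyl]-3-tert-butoxycyclobut-2-en-1-one (racemic) | O=C1C=C(OC(C)(C)C)C1Cc1c(OCc2ccccc2)c(C)c(OC)c(C(=O)C(C)C)c1OCc1ccccc1
A10 | alternative 3 | [3-[2,6-bis(benzyloxy)-4-methoxy-3-methylphenyl]prop-1-yn-1-yl]oxy-tri(propan-2-yl)silane | CC(C)[Si](OC#CCc1c(OCc2ccccc2)c(C)c(OC)cc1OCc1ccccc1)(C(C)C)C(C)C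
A11 | alternative 3 | 2-[[2,6-bis(benzyloxy)-4-methoxy-3-methylphenyl]methyl]-6-[[2,6-bis(benzyloxy)-4-methoxy-3-methyl-5-(2-methylpropanoyl)phenyl]methyl]-5-tert-butoxy-3-[tri(propan-2-yl)silyloxy]phenol | Oc1c(Cc2c(OCc3ccccc3)c(C)c(OC)c(C(=O)C(C)C)c2OCc2ccccc2)c(OC(C)(C)C)cc(O[Si](C(C)C)(C(C)C)C(C)C)c1Cc1c(OCc2ccccc2)c(C)c(OC)cc1OCc1ccccc1
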